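Subtract Friday's run from Thursday's, reading by reading, before arguing about the flask at c(partner) = 0.150 M.

all flasks: substrate 0.050 M
- Friday's: partner 0.21 M; run made earlier
- Thursday's: partner 0.33 M; run made earlier
- flask: partner 0.150 M; time 80 min

| run | time / min | target / % |
|---|---|---|
| Friday's | 3.00 | 23.3 |
| Friday's | 5.00 | 29.9 |
| Friday's | 8.00 | 34.5 |
| Friday's | 15.0 | 34.7 |
| Friday's | 25.0 | 28.8 |
| Friday's | 50.0 | 19.8 |
| Thursday's | 3.00 | 22.4 |
| Thursday's | 5.00 | 28.7 |
| Thursday's | 8.00 | 36.6 |
| Thursday's | 15.0 | 36.7 |
| Thursday's | 25.0 | 29.0 |
| Thursday's | 50.0 | 19.6 |

(scatter of a reading: 1 percentage point)



- the best time, 80 min at the latest, for target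
- the amount of target, in percent of the substrate charged, at that time
- the first time at which target reaches 26%, in the same percent, in min

One chemist holds that c(partner) does not matter for target, so the flask can be read off the two runs. The other holds that target forms in proportion to c(partner). Her view asks Thursday's run to rise 1.57 times as fast as Friday's, yet at 3.00 min Thursday's reads 22.4% against Friday's 23.3%. She answers that at 8.00 min Thursday's stands 2.1 percentage points higher, more than the 1.4 points scatter of one difference.

My own reckoning takes all 6 differences. Their mean is 0.33 points, smaller than its scatter of 0.58 points. So I take the mean of the two runs at a given time as the large term, which belongs to c(partner) = 0.270 M, and compute a small term for the flask. This partner correction is the mean difference per molar times the distance of the flask's c(partner) from that midpoint, and it comes to −0.33 points. At 8.00 min that gives 35.2% for the flask, a reading time and not a peak.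

The forecast, reckoned separately, takes the first side: “Formation therefore looks essentially independent of partner here”. It puts the best at 11 min with 36%, and the level asked at 3.9 min.

The flask gives 37.0% at 11.4 min, and the level asked at 4.01 min.

    partner + intermediate A ⇌ intermediate B (K = 1.05 M⁻¹, k = 0.466 M⁻¹ min⁻¹)
    substrate → intermediate A (k = 0.0592 min⁻¹)
    target ⇌ isomer of the product (K = 2.50, k = 0.0524 min⁻¹)
    substrate → target (k = 0.0976 min⁻¹)

Up to 40.0 min substrate, the limiting reagent, fell to 0.189% in the flask, passing into target at 1.6 times its rate into intermediate A at the start, while target passed on into isomer of the product. By 80.0 min the flask held target at 18.0%, isomer of the product at 44.2% and intermediate B at 5.06%; the step to intermediate B is where the second chemist's proportion to c(partner) stands in the scheme, and taking c(partner) from Friday's value to the flask's leaves the highest amount of target, without scatter, at 37.0% against 37.0%. The flask held 35.3% at 8.00 min, beside the corrected 35.2%. The same correction, on the mean readings at 15.0 min and 25.0 min, gives 32.0% for the flask stopped at 20.0 min, which holds 32.6%.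

The earlier runs and the new flask stem from a simulated flask on assumed constants, and the scatter is random.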